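The easy step is to set the two ways out of Z side by side, in set-ups charged alike.

common to all: G 0.50 µM
- cedar: Z 0.50 mM; a single well-mixed tank run continuously and read at steady state, 12 min in it on average
- maple: Z 0.50 mM; a tube with plug flow, the mixed feed as stated, residence time 12 min; time 12 min
- ash: Z 0.50 mM; everything together in a closed stirred flask, run for 12 min; time 12 min
- birch: Z 0.50 mM (fed, over 9.60 min); a stirred flask in which Z is dosed at a steady rate over 9.60 min without added volume, worked up at 12 min; time 12 min

    2 Z → Z2 (k1 = 18 /M/s)
    Z.G → G + Q (k2 = 120 /s)
    Z + G ⇌ Z.G (K3 = 230 /M, k3 = 71000 /M/s)

- percent here means Z units held: one Z2 counts as two
- two of one species on the left: rate k times its square, two consumed each time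
- the stated concentrations are those of everything mixed, before any reaction; amounts are the same in each set-up
- the feed brings no volume worth counting
- run time (maple): 12 min

1. the set-up with the highest amount of Q at the outlet or at the end, in percent of the Z put in ("none" if the first two lie within 2 percentage points) (cedar / maple / ash / birch / none)
2. amount of Q at the outlet or at the end, in percent of the Z put in, cedar
3. amount of Q at the outlet or at the end, in percent of the Z put in, maple
4. amount of Q at the outlet or at the end, in percent of the Z put in, ash
5. amount of Q at the outlet or at the end, in percent of the Z put in, birch

The first chemist counts at the charge in ash: Z enters Z.G 2.0 times as fast as it goes to Z2, forward rate of binding alone, so she expects 66.4% of Z to end as Q, and about that figure from each vessel, since the charges are equal.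

The second chemist answers that binding is not yet product. Z.G falls back at 309 /s and goes on to Q at 120 /s, so a share of 28.0% of the binding goes forward. The equilibrium constant times c(Z) at the start in ash is 0.12, so free G can be taken at its charge, and Q forms with a pseudo-first-order constant of 0.00994 /s. Set against the loss of Z to Z2, this gives 0.276 mM, the crossover concentration, the c(Z) at which Z turns into Q as fast as into Z2. The charge stands above it, so at the charge the ratio of the Q path to the Z2 path is 0.552, but that ratio grows as c(Z) falls, and on this view the vessels part by how low each holds c(Z) while Z is used.

By hand, for ash and for maple, whose every slice of feed ages like a closed flask, I average the part going to Q from the charge down to zero. Running down to zero is fair, since the tail half-life of 1.16 min is shorter than the 12 min allowed. This gives 57.1%. For cedar, a mixed tank, and birch, dosed over 9.60 min, my hand reckoning stops.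

The forecast sides with the second chemist: birch best, with cedar 75%, maple 56.1%, ash 56.1% and birch 79.2%, on the ground that “Low Z favours first-order catalysis over second-order dimerisation”. Its ash figure stands 1.00 percentage point below mine.

The simulation gives birch at 79.1%, cedar 75.0%, and maple and ash both 56.1%; the first chemist's flat view keeps one region, the pair maple and ash, which agree, though not at her 66.4%. Cedar read 0.0528 mM of Z in the tank, below the crossover concentration, and its part to Q, 83.9%, times the 89.4% of Z converted makes 75.1%. A neighbour of ash charged with 0.12 mM of Z starts below it too; its averaged part reckons at 83.0%, and that flask gave 82.8%.

The constants belong to no real substance; the flask was simulated.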